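The rate constants are made up, and the outcome is calculated.

The pitfall here is to reckon the share of links from the first end groups remaining, when their concentration stands as one factor in the link rate and the ring rate alike and so drops out of the ratio.

the same everywhere: first end groups 0.10 M
- noon: second end groups 0.900 equiv; one stirred flow tank at steady state, fed with the mixture as stated, mean residence time 4.0 min
- spring: second end groups 0.900 equiv (fed, over 3.20 min); a stirred flask in which second end groups is dosed at a steady rate over 3.20 min without added volume, worked up at 4.0 min; time 4.0 min
- midnight: second end groups 0.900 equiv; a closed flask charged with all of it at once and left for 4.0 min; time 4.0 min
- dawn: second end groups 0.900 equiv; a single well-mixed tank run continuously and read at steady state, 20.0 min in it on average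

    first end groups + second end groups → links (k1 = 2.8 M⁻¹ min⁻¹)
    first end groups + second end groups → rings, rate k2*[first end groups] as long as [second end groups] is above zero (k2 = 0.11 min⁻¹)
    first end groups + links ⇌ idle adduct, settled at all times (K3 = 14 M⁻¹)

1. order of the set-ups by the share of links in all that became links or rings, at the outlet or at the end, highest first (noon / spring / midnight / dawn)
2. share of links in all that became links or rings, at the outlet or at the end, noon
3. share of links in all that became links or rings, at the outlet or at the end, spring
4. share of links in all that became links or rings, at the outlet or at the end, midnight
5. share of links in all that became links or rings, at the outlet or at the end, dawn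

- in percentages every species weighs as the first end groups in it: one idle adduct counts as two
- for links the idle adduct is counted in
- the stated concentrations are those of everything mixed, before any reaction; amounts are the same in each set-up
- the feed brings no volume worth counting
- in an amount of links, one idle adduct counts as one links
- run time (spring): 4.0 min

Write a and b for the free first and second end groups. The selectivity, link rate over ring rate, is b/b*, where b* is the break-even concentration, the ring constant over the link constant, 0.0393 M, so product formed at b is a share b/(b+b*) links while b is above zero. Second end groups, the limiting reagent, are used at the link constant times a times (b+b*).

We reckon midnight. From 0.0900 M of second end groups the selectivity in midnight starts at 2.29 and second end groups go at 0.0362 M min⁻¹. The ratio a/b starts at 1.11, and the adduct takes further first end groups, its constant times a being 1.40 at the start, so we freeze a/b at one. The rate law then integrates to b = 0.0319 M at 4.0 min. By then the factor (b+b*) has shrunk 1.82-fold and a 3.13-fold, leaving a rate of 0.00637 M min⁻¹. Dividing the ring rate by the rate of use of b gives rings = b* ln((b₀+b*)/(b+b*)), with b₀ the starting b, which is 0.0234 M, so our midnight share is 59.7%.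

The forecast, holding that dosing keeps second end groups low, “which favours rings”, gave midnight > noon > spring > dawn, with noon 61.9%, spring 46.3%, dawn 36.1% and midnight 65.8%, which stands above our figure.

The simulation gives midnight > noon > spring > dawn, with noon 53.8%, spring 38.6%, midnight 59.6% and dawn 31.3%. At 4.00 min midnight holds 35.3% of its own charge of second end groups, against our 35.4%. In dawn, a tank, product forms at the one concentration of second end groups 0.0179 M, and b/(b+b*) gives 31.3%.

The neighbouring flask is midnight with 0.25 M of first end groups, the equivalents held, and its selectivity starts at 5.73. The same freeze gives b = 0.0477 M and a share of 75.4%. The simulation gives that neighbouring flask 76.7%, a little more than our figure, with 27% of its charged second end groups still there against our 21.2%.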